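**Retrosynthetic overview**

- Last disconnection: the bond from the quaternary ring carbon to the styryl arm. A tertiary radical (from the ring carboxylic acid) adds to a coumarin-bearing styryl sulfone anti to the neighbouring aryl group, which joins the two coumarins and sets the quaternary centre.
- Before that: the methyl on the quaternary carbon comes from ester enolate methylation, and the vinylic hydrogen of the ring alkene from decarbonylation of a formyl group.
- Key disconnection: the cyclohexene (ring C; C1 quaternary, C2 benzylic CH, C3=C4(CH3), C5H2, C6H2) is cut at C2–C3 and C5–C6 into a Morita–Baylis–Hillman carbonate (C2, C1, C6) and 3-methylbut-2-enal (C3, C4, C5 and the C4 methyl). One amine-mediated (3+3) annulation joins them and sets C2.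
- Enabling feature: C3–C4(CH3)–C5 of ring C is the α,β,γ-carbon set of 3-methylbut-2-enal, held between C2 and C6, which are 1,3-related through C1 exactly like the carbinol and methylene carbons of an acrylate-derived allyl unit.
- Ring order: coumarin pyranone ring first (one building block, used twice), then ring C in the key step; the second coumarin arrives intact in the last step.

Key step: step 5

Of the pseudoenantiomeric catalysts (DHQD)2PHAL and (DHQ)2PHAL, the one that gives the 2S benzylic centre shown is used.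

**Route**

Step 1
Reactants: 1 5-bromo-2-hydroxy-4-methoxybenzaldehyde; 2 ethyl (triphenylphosphoranylidene)acetate
Product: 3 6-bromo-7-methoxy-2H-chromen-2-one
Conditions: PhNEt2, 215 °C (reflux)
Reagents that add atoms: 2 ethyl (triphenylphosphoranylidene)acetate, CCOC(=O)C=P(c1ccccc1)(c1ccccc1)c1ccccc1
Why: Wittig olefination of the salicylaldehyde, followed at this temperature by E/Z isomerisation and lactonisation of the ortho-hydroxycinnamate, should give the coumarin ring in one flask.

Step 2
Reactants: 3 6-bromo-7-methoxy-2H-chromen-2-one; 4 carbon monoxide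
Product: 5 7-methoxy-2-oxo-2H-chromene-6-carbaldehyde
Conditions: PdCl2(PPh3)2 (3 mol %), CO (1 atm), HCO2Na, DMF, 100 °C
Reagents that add atoms: 4 carbon monoxide, [C-]#[O+]
Why: Palladium-catalysed reductive carbonylation of the aryl bromide (oxidative addition, CO insertion, hydride from formate, reductive elimination) should install the formyl group without touching the lactone.

Step 3
Reactants: 5 7-methoxy-2-oxo-2H-chromene-6-carbaldehyde; 6 tert-butyl acrylate
Product: 7 tert-butyl 2-[hydroxy(7-methoxy-2-oxo-2H-chromen-6-yl)methyl]prop-2-enoate (racemic)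
Conditions: DABCO (1 equiv), excess 6 as solvent, rt, several days
Reagents that add atoms: 6 tert-butyl acrylate, C=CC(=O)OC(C)(C)C
Why: Morita–Baylis–Hillman reaction; the DABCO–acrylate zwitterion adds to the aldehyde and releases the amine, giving a racemic carbinol whose stereocentre is made planar again in step 5.

Step 4
Reactants: 7 tert-butyl 2-[hydroxy(7-methoxy-2-oxo-2H-chromen-6-yl)methyl]prop-2-enoate; 8 di-tert-butyl dicarbonate
Product: 9 tert-butyl 2-{[(tert-butoxycarbonyl)oxy](7-methoxy-2-oxo-2H-chromen-6-yl)methyl}prop-2-enoate (racemic)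
Conditions: DMAP (10 mol %), CH2Cl2, 0 °C to rt
Reagents that add atoms: 8 di-tert-butyl dicarbonate, CC(C)(C)OC(=O)OC(=O)OC(C)(C)C
Why: DMAP-catalysed acylation of the secondary alcohol should give the carbonate, which is both the leaving group and the source of tert-butoxide base in the key step.

Step 5
Reactants: 9 tert-butyl 2-{[(tert-butoxycarbonyl)oxy](7-methoxy-2-oxo-2H-chromen-6-yl)methyl}prop-2-enoate; 10 3-methylbut-2-enal
Product: 13 tert-butyl (2S)-3-formyl-2-(7-methoxy-2-oxo-2H-chromen-6-yl)-4-methylcyclohex-3-ene-1-carboxylate (C1 epimers), via prenal dienamine 11 (not isolated), via C-allylated dienamine 12 (not isolated)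
Conditions: 10 (1.5 equiv), pyrrolidine (1.2 equiv), 4 Å molecular sieves, toluene, 0 °C to rt; then 9, (DHQD)2PHAL or (DHQ)2PHAL (10 mol %, pseudoenantiomer giving the 2S product), rt to 40 °C; then aq. AcOH/NaOAc, rt (pyrrolidine is released again)
Reagents that add atoms: 10 3-methylbut-2-enal, CC(C)=CC=O
Why: Proposed new method: the quinuclidine nitrogen of the catalyst displaces the carbonate in an SN2′ step to give an allylammonium tert-butoxide, dienamine 11 attacks its benzylic terminus through the α-carbon in a second SN2′ step (C2–C3 bond), tert-butoxide returns the iminium ion to dienamine 12, whose terminal γ-carbon then adds to the regenerated acrylate CH2 (C5–C6 bond), and hydrolysis should give the conjugated enal. The closest known reaction types are the cinchona Lewis base-catalysed allylic alkylation of Morita–Baylis–Hillman carbonates, the Stork α-alkylation of dienamines and dienamine-mediated intramolecular vinylogous Michael cyclisations. Ring C closes in a 6-endo-trig mode onto the acrylate, the only alternative through the α-carbon being a four-membered ring. C2 is the only lasting stereocentre and is set under catalyst control in the attack on the catalyst-bound allylammonium ion, which is planar at C2 so that the racemic carbonate converges; C3 becomes sp2 and C1 is left epimeric because it is reset in step 10. The step needs benzylic instead of CH2 attack (secured by the SN2′–SN2′ Lewis base pathway), α- before γ-attack of the dienamine (the kinetic preference of linear dienamines for C-alkylation next to the formyl carbon) and a double bond that ends at C3=C4 (secured by conjugation to the formyl group).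

Step 6
Reactants: 13 tert-butyl (2S)-3-formyl-2-(7-methoxy-2-oxo-2H-chromen-6-yl)-4-methylcyclohex-3-ene-1-carboxylate
Product: 14 tert-butyl (2S)-2-(7-methoxy-2-oxo-2H-chromen-6-yl)-4-methylcyclohex-3-ene-1-carboxylate (C1 epimers)
Conditions: [Rh(cod)Cl]2 (5 mol %), 1,3-bis(diphenylphosphino)propane (10 mol %), p-xylene, 140 °C
Reagents that add atoms: none
Why: Tsuji–Wilkinson-type decarbonylation (oxidative addition of the formyl C–H to monovalent rhodium, CO extrusion, C–H reductive elimination) should replace the vinylic CHO by H with the double bond kept at C3=C4 and C2 untouched.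

Step 7
Reactants: 14 tert-butyl (2S)-2-(7-methoxy-2-oxo-2H-chromen-6-yl)-4-methylcyclohex-3-ene-1-carboxylate; 15 iodomethane
Product: 16 tert-butyl (2R)-2-(7-methoxy-2-oxo-2H-chromen-6-yl)-1,4-dimethylcyclohex-3-ene-1-carboxylate (C1 epimers; same spatial arrangement at C2, descriptor changes by priority)
Conditions: KN(SiMe3)2, THF, −78 °C; then MeI, −78 to −40 °C
Reagents that add atoms: 15 iodomethane, CI
Why: Deprotonation α to the ester and C-methylation of the potassium enolate should give the quaternary carbon; the C1 epimer ratio does not matter because C1 becomes a planar radical in step 10.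

Step 8
Reactants: 16 tert-butyl (2R)-2-(7-methoxy-2-oxo-2H-chromen-6-yl)-1,4-dimethylcyclohex-3-ene-1-carboxylate
Product: 17 (2R)-2-(7-methoxy-2-oxo-2H-chromen-6-yl)-1,4-dimethylcyclohex-3-ene-1-carboxylic acid (C1 epimers)
Conditions: Me3SiOTf, 2,6-lutidine, CH2Cl2, 0 °C; aq. NH4Cl
Reagents that add atoms: none
Why: Silyl triflate-mediated tert-butyl ester cleavage (silyl ester plus isobutene) under lutidine buffering should free the acid without protonating the trisubstituted alkene, which could otherwise lactonise onto the acid.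

Step 9
Reactants: 5 7-methoxy-2-oxo-2H-chromene-6-carbaldehyde; 18 diethyl [(benzenesulfonyl)methyl]phosphonate
Product: 19 6-[(E)-2-(benzenesulfonyl)ethenyl]-7-methoxy-2H-chromen-2-one
Conditions: NaH, THF, 0 °C; then 5, 0 °C to rt
Reagents that add atoms: 18 diethyl [(benzenesulfonyl)methyl]phosphonate, CCOP(=O)(CS(=O)(=O)c1ccccc1)OCC
Why: Horner–Wadsworth–Emmons olefination with the sulfonyl-stabilised phosphonate anion should give the E-vinyl sulfone selectively.

Step 10
Reactants: 17 (2R)-2-(7-methoxy-2-oxo-2H-chromen-6-yl)-1,4-dimethylcyclohex-3-ene-1-carboxylic acid; 19 6-[(E)-2-(benzenesulfonyl)ethenyl]-7-methoxy-2H-chromen-2-one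
Product: 20 6-[(E)-2-[(1R,2S)-2-(7-methoxy-2-oxo-2H-chromen-6-yl)-1,4-dimethylcyclohex-3-en-1-yl]ethenyl]-7-methoxy-2H-chromen-2-one (CNP0415737.1)
Conditions: Ir[dF(CF3)ppy]2(dtbbpy)PF6 (1 mol %), K2HPO4, DMF, 450 nm LEDs, rt, degassed
Reagents that add atoms: 19 6-[(E)-2-(benzenesulfonyl)ethenyl]-7-methoxy-2H-chromen-2-one, COc1cc2oc(=O)ccc2cc1/C=C/S(=O)(=O)c1ccccc1
Why: Photoredox decarboxylative alkenylation (radical addition–elimination on a β-sulfonyl styrene): the excited iridium complex oxidises the carboxylate, loss of CO2 gives the tertiary C1 radical, which should add to the sulfonyl-bearing carbon of 19 on the face opposite the pseudoaxial C2 aryl group (1,2-induction; methyl ends cis to the aryl group as required) and then lose the sulfonyl radical to give the E-styrene.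

**Compound list**

1 | 5-bromo-2-hydroxy-4-methoxybenzaldehyde | O=Cc1cc(Br)c(OC)cc1O | starting material
2 | ethyl (triphenylphosphoranylidene)acetate | CCOC(=O)C=P(c1ccccc1)(c1ccccc1)c1ccccc1 | starting material
3 | 6-bromo-7-methoxy-2H-chromen-2-one | COc1cc2oc(=O)ccc2cc1Br | intermediate
4 | carbon monoxide | [C-]#[O+] | starting material
5 | 7-methoxy-2-oxo-2H-chromene-6-carbaldehyde | COc1cc2oc(=O)ccc2cc1C=O | intermediate
6 | tert-butyl acrylate | C=CC(=O)OC(C)(C)C | starting material
7 | tert-butyl 2-[hydroxy(7-methoxy-2-oxo-2H-chromen-6-yl)methyl]prop-2-enoate (racemic) | COc1cc2oc(=O)ccc2cc1C(O)C(=C)C(=O)OC(C)(C)C | intermediate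
8 | di-tert-butyl dicarbonate | CC(C)(C)OC(=O)OC(=O)OC(C)(C)C | starting material
9 | tert-butyl 2-{[(tert-butoxycarbonyl)oxy](7-methoxy-2-oxo-2H-chromen-6-yl)methyl}prop-2-enoate (racemic) | COc1cc2oc(=O)ccc2cc1C(OC(=O)OC(C)(C)C)C(=C)C(=O)OC(C)(C)C | intermediate
10 | 3-methylbut-2-enal | CC(C)=CC=O | starting material
11 | 1-[(1E)-3-methylbuta-1,3-dien-1-yl]pyrrolidine | C=C(C)/C=C/N1CCCC1 | intermediate
12 | tert-butyl (3R)-3-(7-methoxy-2-oxo-2H-chromen-6-yl)-5-methyl-2-methylidene-4-(pyrrolidin-1-ylmethylidene)hex-5-enoate | C=C(C)C(=CN1CCCC1)[C@@H](C(=C)C(=O)OC(C)(C)C)c1cc2ccc(=O)oc2cc1OC | intermediate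
13 | tert-butyl (2S)-3-formyl-2-(7-methoxy-2-oxo-2H-chromen-6-yl)-4-methylcyclohex-3-ene-1-carboxylate (C1 epimers) | CC(C)(C)OC(=O)C1CCC(C)=C(C=O)[C@@H]1c1cc2ccc(=O)oc2cc1OC | intermediate
14 | tert-butyl (2S)-2-(7-methoxy-2-oxo-2H-chromen-6-yl)-4-methylcyclohex-3-ene-1-carboxylate (C1 epimers) | CC(C)(C)OC(=O)C1CCC(C)=C[C@@H]1c1cc2ccc(=O)oc2cc1OC | intermediate
15 | iodomethane | CI | starting material
16 | tert-butyl (2R)-2-(7-methoxy-2-oxo-2H-chromen-6-yl)-1,4-dimethylcyclohex-3-ene-1-carboxylate (C1 epimers) | CC(C)(C)OC(=O)C1(C)CCC(C)=C[C@@H]1c1cc2ccc(=O)oc2cc1OC | intermediate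
17 | (2R)-2-(7-methoxy-2-oxo-2H-chromen-6-yl)-1,4-dimethylcyclohex-3-ene-1-carboxylic acid (C1 epimers) | OC(=O)C1(C)CCC(C)=C[C@@H]1c1cc2ccc(=O)oc2cc1OC | intermediate
18 | diethyl [(benzenesulfonyl)methyl]phosphonate | CCOP(=O)(CS(=O)(=O)c1ccccc1)OCC | starting material
19 | 6-[(E)-2-(benzenesulfonyl)ethenyl]-7-methoxy-2H-chromen-2-one | COc1cc2oc(=O)ccc2cc1/C=C/S(=O)(=O)c1ccccc1 | intermediate
20 | 6-[(E)-2-[(1R,2S)-2-(7-methoxy-2-oxo-2H-chromen-6-yl)-1,4-dimethylcyclohex-3-en-1-yl]ethenyl]-7-methoxy-2H-chromen-2-one | COc1cc2oc(=O)ccc2cc1/C=C/[C@@]1(C)CCC(C)=C[C@@H]1c1cc2ccc(=O)oc2cc1OC | target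

**Step count**

Total: 10 steps. Longest linear sequence: 9 steps (steps 1 to 8 and 10); step 9 is a one-step branch from aldehyde 5.

**Steps most likely to fail**

1. Step 5 (proposed new method). The dienamine may be alkylated at the γ-carbon instead of the α-carbon, the enamine nitrogen may be allylated, or the sequence may stall before the ring-closing Michael addition. Fallback with known reaction types, setting out from 9 and returning at 14 (it replaces steps 5 and 6): carbonate 9 is alkylated under the same cinchona Lewis base catalysis (whichever pseudoenantiomer gives the 3R product) with the nitronate of 2-methyl-1-nitroprop-1-ene (C-alkylation at the nitro-bearing carbon), which should give tert-butyl (3R)-3-(7-methoxy-2-oxo-2H-chromen-6-yl)-5-methyl-2-methylidene-4-nitrohex-5-enoate F1. Slow addition of Bu3SnH with AIBN in benzene at 80 °C should then remove the nitro group as an allyl radical, which closes 6-endo onto the 2-substituted acrylate and is reduced, giving 14 with the double bond at C3=C4.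

2. Step 10. The iridium photocatalyst may isomerise the new E-styrene to Z by triplet sensitisation, the hindered tertiary radical may be captured too slowly (hydrodecarboxylation instead), and face selectivity at C1 may be incomplete. Fallback setting out from 17 and returning at 20: photoredox decarboxylative alkynylation of 17 with 1-[(triisopropylsilyl)ethynyl]-1,2-benziodoxol-3(1H)-one, a fast radical trap used before any styrene exists, should give 7-methoxy-6-[(1S,6S)-3,6-dimethyl-6-{[tri(propan-2-yl)silyl]ethynyl}cyclohex-2-en-1-yl]-2H-chromen-2-one F2. Bu4NF should give 6-[(1S,6S)-6-ethynyl-3,6-dimethylcyclohex-2-en-1-yl]-7-methoxy-2H-chromen-2-one F3. Syn-hydroboration with pinacolborane under dicyclohexylborane catalysis should give 7-methoxy-6-[(1S,6R)-3,6-dimethyl-6-[(E)-2-(4,4,5,5-tetramethyl-1,3,2-dioxaborolan-2-yl)ethenyl]cyclohex-2-en-1-yl]-2H-chromen-2-one F4. Suzuki coupling of F4 with bromide 3 (Pd(PPh3)4, K3PO4, dioxane/water) should give 20, the E geometry being fixed by the hydroboration.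

3. Step 6. Oxidative addition at a formyl group flanked by two substituents may be slow, and a rhodium hydride may move the ring double bond into conjugation with the aryl group, which would also erase C2. Fallback setting out from 13 and returning at 14: Pinnick oxidation (NaClO2, NaH2PO4, 2-methylbut-2-ene) should give (6S)-5-(tert-butoxycarbonyl)-6-(7-methoxy-2-oxo-2H-chromen-6-yl)-2-methylcyclohex-1-ene-1-carboxylic acid F5. DCC and N-hydroxypyridine-2-thione should give the Barton ester 1-tert-butyl 3-(2-sulfanylidenepyridin-1(2H)-yl) (2S)-2-(7-methoxy-2-oxo-2H-chromen-6-yl)-4-methylcyclohex-3-ene-1,3-dicarboxylate F6. Barton decarboxylation of F6 at 110 to 130 °C with tert-butyl thiol should give 14 through a σ-vinyl radical that takes up hydrogen without moving the double bond.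

**Further compounds**

F1 | step 5 | tert-butyl (3R)-3-(7-methoxy-2-oxo-2H-chromen-6-yl)-5-methyl-2-methylidene-4-nitrohex-5-enoate (C4 epimers) | C=C(C)C([N+](=O)[O-])[C@@H](C(=C)C(=O)OC(C)(C)C)c1cc2ccc(=O)oc2cc1OC
F2 | step 10 | 7-methoxy-6-[(1S,6S)-3,6-dimethyl-6-{[tri(propan-2-yl)silyl]ethynyl}cyclohex-2-en-1-yl]-2H-chromen-2-one | CC(C)[Si](C(C)C)(C(C)C)C#C[C@@]1(C)CCC(C)=C[C@@H]1c1cc2ccc(=O)oc2cc1OC
F3 | step 10 | 6-[(1S,6S)-6-ethynyl-3,6-dimethylcyclohex-2-en-1-yl]-7-methoxy-2H-chromen-2-one | C#C[C@@]1(C)CCC(C)=C[C@@H]1c1cc2ccc(=O)oc2cc1OC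
F4 | step 10 | 7-methoxy-6-[(1S,6R)-3,6-dimethyl-6-[(E)-2-(4,4,5,5-tetramethyl-1,3,2-dioxaborolan-2-yl)ethenyl]cyclohex-2-en-1-yl]-2H-chromen-2-one | CC1(C)OB(/C=C/[C@@]2(C)CCC(C)=C[C@@H]2c2cc3ccc(=O)oc3cc2OC)OC1(C)C
F5 | step 6 | (6S)-5-(tert-butoxycarbonyl)-6-(7-methoxy-2-oxo-2H-chromen-6-yl)-2-methylcyclohex-1-ene-1-carboxylic acid (C5 epimers) | CC(C)(C)OC(=O)C1CCC(C)=C(C(=O)O)[C@@H]1c1cc2ccc(=O)oc2cc1OC
F6 | step 6 | 1-tert-butyl 3-(2-sulfanylidenepyridin-1(2H)-yl) (2S)-2-(7-methoxy-2-oxo-2H-chromen-6-yl)-4-methylcyclohex-3-ene-1,3-dicarboxylate (C1 epimers) | CC(C)(C)OC(=O)C1CCC(C)=C(C(=O)ON2C=CC=CC2=S)[C@@H]1c1cc2ccc(=O)oc2cc1OC
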